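**Retrosynthetic overview**

- The strategy rests on ring B. Its oxygens at C2' and C5' are para to each other, a third oxygen sits at C3', and C4' and C6' carry hydrogen. This is the atom pattern of a 3-alkoxy-2-silyloxyfuran (C2'–C5', with the former ring oxygen ending on C5') joined across a two-carbon alkyne unit (C1', C6').
- Key disconnection: C1'–C2' and C5'–C6', by Diels–Alder addition of a 3-benzyloxy-2-silyloxyfuran to a 2-ethynylchromone, followed by aromatizing opening of the oxygen bridge. Ring B is formed last, on the finished chromone (rings A and C).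
- Ring C: C-acetylation of 3,4,5-trimethoxyphenol, Claisen condensation with ethyl diethoxyacetate, cyclodehydration and acetal hydrolysis to the chromone-2-carbaldehyde, then Seyferth–Gilbert homologation to the alkyne.
- Furan: O-benzylation of α-hydroxy-γ-butyrolactone, selenoxide dehydrogenation to the butenolide, silylation.
- End game: benzylation of O5', silyl-to-methyl exchange at O2', then a single BCl3 operation that removes both benzyl groups and the chelated 5-O-methyl group, because BCl3 would not spare aryl benzyl ethers in a separate demethylation.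

Key step: step 7

Remark: the target has no stereocentre, so racemic α-hydroxy-γ-butyrolactone is used; primed locants refer to ring B of the flavone.

**Route**

Step 1
Reactants: 1 3,4,5-trimethoxyphenol
Product: 3 1-(6-hydroxy-2,3,4-trimethoxyphenyl)ethan-1-one, via difluoroboron chelate 2 (not isolated)
Conditions: AcOH, BF3·OEt2, 90 °C; then H2O/EtOH, 70 °C
Reagents that add atoms: acetic acid, CC(=O)O
Why: BF3-mediated Friedel–Crafts (Fries-type) C-acylation should occur at one of the two equivalent positions ortho to the phenol of this activated ring, and trapping of the product as the chelate 2 stops the reaction at monoacylation until aqueous work-up releases 3.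

Step 2
Reactants: 3 1-(6-hydroxy-2,3,4-trimethoxyphenyl)ethan-1-one; 4 ethyl 2,2-diethoxyacetate
Product: 7 5,6,7-trimethoxy-4-oxo-4H-chromene-2-carbaldehyde, via diketone acetal 5 (not isolated), via chromone acetal 6 (not isolated)
Conditions: NaH (3 equiv), THF, 0 → 65 °C; then HCl in EtOH, 60 °C; then 2 M aq HCl, 60 °C; PhMe azeotrope
Reagents that add atoms: water, O
Why: Crossed Claisen condensation of the sodium dianion of 3 with ester 4 should give the 1,3-diketone 5, dry acid then closes the chromone by addition of the only phenol oxygen to the acetal-side carbonyl and loss of water, and aqueous acid finally unmasks the non-enolisable aldehyde.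

Step 3
Reactants: 7 5,6,7-trimethoxy-4-oxo-4H-chromene-2-carbaldehyde
Product: 8 2-ethynyl-5,6,7-trimethoxy-4H-chromen-4-one
Conditions: (MeO)2P(O)CHN2, KOtBu, THF, −78 → −20 °C
Reagents that add atoms: dimethyl (diazomethyl)phosphonate, COP(=O)(OC)C=[N+]=[N-]
Why: Seyferth–Gilbert homologation (Horner–Wadsworth–Emmons addition to the aldehyde, loss of N2 from the diazoalkene and 1,2-hydrogen shift of the alkylidene carbene) should give the terminal alkyne, and the methanol-free, low-temperature variant with a hindered base is chosen so that no small alkoxide adds to the pyranone or to the acceptor alkyne.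

Step 4
Reactants: 9 rac-3-hydroxydihydrofuran-2(3H)-one (α-hydroxy-γ-butyrolactone)
Product: 10 rac-3-(benzyloxy)dihydrofuran-2(3H)-one
Conditions: BnBr, Ag2O, CH2Cl2, rt, dark
Reagents that add atoms: benzyl bromide, BrCc1ccccc1
Why: Ag2O-promoted Williamson-type benzylation etherifies the secondary alcohol under essentially neutral conditions, so the lactone should not open.

Step 5
Reactants: 10 rac-3-(benzyloxy)dihydrofuran-2(3H)-one
Product: 13 3-(benzyloxy)furan-2(5H)-one, via α-selenide 11 (not isolated), via selenoxide 12 (not isolated)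
Conditions: LiN(iPr)2, THF, −78 °C; PhSeBr; then H2O2 (30%), pyridine, CH2Cl2, 0 °C → rt
Reagents that add atoms: none
Why: α-Selenenylation of the lithium enolate followed by selenoxide syn-elimination, the classical lactone dehydrogenation, can only eliminate toward C4 because C3 has no other β-hydrogen, and this destroys the stereocentre.

Step 6
Reactants: 13 3-(benzyloxy)furan-2(5H)-one
Product: 14 3-(benzyloxy)-2-[(tert-butyldimethylsilyl)oxy]furan
Conditions: TBSOTf, Et3N, CH2Cl2, 0 °C; used directly after filtration through basic alumina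
Reagents that add atoms: tert-butyldimethylsilyl trifluoromethanesulfonate, CC(C)(C)[Si](C)(C)OS(=O)(=O)C(F)(F)F
Why: Soft enolisation (O-silylation of the butenolide carbonyl and removal of a C5 proton by Et3N) aromatises the ring to the 2-silyloxyfuran, the standard preparation of such dienes.

Step 7
Reactants: 8 2-ethynyl-5,6,7-trimethoxy-4H-chromen-4-one; 14 3-(benzyloxy)-2-[(tert-butyldimethylsilyl)oxy]furan
Product: 16 2-{3-(benzyloxy)-2-[(tert-butyldimethylsilyl)oxy]-5-hydroxyphenyl}-5,6,7-trimethoxy-4H-chromen-4-one, via oxanorbornadiene adduct 15 (not isolated)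
Conditions: 14 (1.5 equiv), PhMe, 90 °C, sealed tube
Reagents that add atoms: none
Why: Proposed new method: furan 14 is a cyclic ketene-acetal diene with its largest HOMO coefficient at C5, and the alkyne of 8 is a vinylogous ynoate whose terminal carbon is made electrophilic by the C4 carbonyl acting through C2=C3, so furan C5 should bond to the terminal carbon (C5'–C6') and furan C2 to the internal carbon (C1'–C2'), either in a concerted asynchronous (4+2) cycloaddition or by conjugate addition followed by closure of the allenyl enolate on the silyloxocarbenium carbon. The closest known reaction type is the Diels–Alder reaction of 2-silyloxyfurans with propiolates, ynones and acetylenedicarboxylates, which gives hydroquinone monosilyl ethers after bridge opening; an alkyne activated only through a 4-pyranone ring has not been shown as the acceptor. Ring B closes in an intermolecular (4+2) mode as the six-membered carbocycle of the 7-oxanorbornadiene 15. In 15 the C2'–O bridge bond ionises with lone-pair assistance from the silyloxy group and loss of the C5' proton aromatises, so the two bridgehead stereocentres are transient (racemic, relative configuration fixed by the bridge) and 16 has none. The step needs regioselectivity (chromone beside the silyloxy carbon) and a one-directional bridge opening; the first is secured by the matched polarisation of diene and alkyne, the second because only the silyl-ketal bridgehead can carry the cation.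

Step 8
Reactants: 16 2-{3-(benzyloxy)-2-[(tert-butyldimethylsilyl)oxy]-5-hydroxyphenyl}-5,6,7-trimethoxy-4H-chromen-4-one
Product: 17 2-{3,5-bis(benzyloxy)-2-[(tert-butyldimethylsilyl)oxy]phenyl}-5,6,7-trimethoxy-4H-chromen-4-one
Conditions: BnOH, PPh3, DIAD, THF, 0 °C → rt
Reagents that add atoms: benzyl alcohol, OCc1ccccc1
Why: Mitsunobu etherification alkylates the only free phenol under neutral conditions, which avoids the aryl silyl ether cleavage or migration expected with carbonate base and benzyl bromide.

Step 9
Reactants: 17 2-{3,5-bis(benzyloxy)-2-[(tert-butyldimethylsilyl)oxy]phenyl}-5,6,7-trimethoxy-4H-chromen-4-one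
Product: 19 2-[3,5-bis(benzyloxy)-2-methoxyphenyl]-5,6,7-trimethoxy-4H-chromen-4-one, via tetrabutylammonium phenoxide 18 (not isolated)
Conditions: Bu4NF (1.1 equiv), THF, 0 °C; then MeI (5 equiv), 0 °C → rt
Reagents that add atoms: iodomethane, CI
Why: Fluoride cleaves the aryl silyl ether to a naked tetrabutylammonium phenoxide that should be methylated in situ by iodomethane (Williamson ether synthesis), the benzyl and methyl ethers being inert.

Step 10
Reactants: 19 2-[3,5-bis(benzyloxy)-2-methoxyphenyl]-5,6,7-trimethoxy-4H-chromen-4-one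
Product: 21 2-(3,5-dihydroxy-2-methoxyphenyl)-5-hydroxy-6,7-dimethoxy-4H-chromen-4-one, via tris(dichloroboryl) ether 20 (not isolated)
Conditions: BCl3 (1 M in CH2Cl2, 6 equiv), C6HMe5 (5 equiv), CH2Cl2, −78 → 0 °C; then H2O
Reagents that add atoms: none
Why: BCl3 ionises the two aryl benzyl ethers at low temperature with Friedel–Crafts capture of the benzyl cations by pentamethylbenzene, and on warming the boron chelated between the C4 carbonyl and O5 should deliver chloride only to the peri 5-O-methyl group (the usual chelation-controlled demethylation of 5-methoxyflavones), leaving the unchelated 6-, 7- and 2'-methyl ethers.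

**Compound list**

1 | 3,4,5-trimethoxyphenol | COc1cc(O)cc(OC)c1OC | starting material
2 | 2,2-difluoro-5,6,7-trimethoxy-4-methyl-1,3,2-benzodioxaborinine (difluoroboron chelate of 3) | CC1=[O+][B-](F)(F)Oc2cc(OC)c(OC)c(OC)c12 | intermediate
3 | 1-(6-hydroxy-2,3,4-trimethoxyphenyl)ethan-1-one | CC(=O)c1c(O)cc(OC)c(OC)c1OC | intermediate
4 | ethyl 2,2-diethoxyacetate | CCOC(=O)C(OCC)OCC | starting material
5 | 4,4-diethoxy-1-(6-hydroxy-2,3,4-trimethoxyphenyl)butane-1,3-dione | CCOC(OCC)C(=O)CC(=O)c1c(O)cc(OC)c(OC)c1OC | intermediate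
6 | 2-(diethoxymethyl)-5,6,7-trimethoxy-4H-chromen-4-one | CCOC(OCC)c1cc(=O)c2c(OC)c(OC)c(OC)cc2o1 | intermediate
7 | 5,6,7-trimethoxy-4-oxo-4H-chromene-2-carbaldehyde | O=Cc1cc(=O)c2c(OC)c(OC)c(OC)cc2o1 | intermediate
8 | 2-ethynyl-5,6,7-trimethoxy-4H-chromen-4-one | C#Cc1cc(=O)c2c(OC)c(OC)c(OC)cc2o1 | intermediate
9 | rac-3-hydroxydihydrofuran-2(3H)-one (α-hydroxy-γ-butyrolactone, racemic) | O=C1OCCC1O | starting material
10 | rac-3-(benzyloxy)dihydrofuran-2(3H)-one (racemic) | O=C1OCCC1OCc1ccccc1 | intermediate
11 | rac-3-(benzyloxy)-3-(phenylselanyl)dihydrofuran-2(3H)-one (racemic) | O=C1OCCC1(OCc1ccccc1)[Se]c1ccccc1 | intermediate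
12 | 3-(benzyloxy)-3-(phenylseleninyl)dihydrofuran-2(3H)-one (racemic mixture of diastereomers at selenium) | O=C1OCCC1(OCc1ccccc1)[Se](=O)c1ccccc1 | intermediate
13 | 3-(benzyloxy)furan-2(5H)-one | O=C1OCC=C1OCc1ccccc1 | intermediate
14 | 3-(benzyloxy)-2-[(tert-butyldimethylsilyl)oxy]furan | CC(C)(C)[Si](C)(C)Oc1occc1OCc1ccccc1 | intermediate
15 | 2-{6-(benzyloxy)-1-[(tert-butyldimethylsilyl)oxy]-7-oxabicyclo[2.2.1]hepta-2,5-dien-2-yl}-5,6,7-trimethoxy-4H-chromen-4-one (racemic, bridge-fixed relative configuration; one enantiomer drawn) | CC(C)(C)[Si](C)(C)O[C@@]12O[C@@H](C=C1OCc1ccccc1)C=C2c1cc(=O)c2c(OC)c(OC)c(OC)cc2o1 | intermediate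
16 | 2-{3-(benzyloxy)-2-[(tert-butyldimethylsilyl)oxy]-5-hydroxyphenyl}-5,6,7-trimethoxy-4H-chromen-4-one | COc1cc2oc(-c3cc(O)cc(OCc4ccccc4)c3O[Si](C)(C)C(C)(C)C)cc(=O)c2c(OC)c1OC | intermediate
17 | 2-{3,5-bis(benzyloxy)-2-[(tert-butyldimethylsilyl)oxy]phenyl}-5,6,7-trimethoxy-4H-chromen-4-one | COc1cc2oc(-c3cc(OCc4ccccc4)cc(OCc4ccccc4)c3O[Si](C)(C)C(C)(C)C)cc(=O)c2c(OC)c1OC | intermediate
18 | tetrabutylammonium 2,4-bis(benzyloxy)-6-(5,6,7-trimethoxy-4-oxo-4H-chromen-2-yl)phenoxide | COc1cc2oc(-c3cc(OCc4ccccc4)cc(OCc4ccccc4)c3[O-])cc(=O)c2c(OC)c1OC.CCCC[N+](CCCC)(CCCC)CCCC | intermediate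
19 | 2-[3,5-bis(benzyloxy)-2-methoxyphenyl]-5,6,7-trimethoxy-4H-chromen-4-one | COc1cc2oc(-c3cc(OCc4ccccc4)cc(OCc4ccccc4)c3OC)cc(=O)c2c(OC)c1OC | intermediate
20 | 2-{3,5-bis[(dichloroboranyl)oxy]-2-methoxyphenyl}-5-[(dichloroboranyl)oxy]-6,7-dimethoxy-4H-chromen-4-one | COc1cc2oc(-c3cc(OB(Cl)Cl)cc(OB(Cl)Cl)c3OC)cc(=O)c2c(OB(Cl)Cl)c1OC | intermediate
21 | 2-(3,5-dihydroxy-2-methoxyphenyl)-5-hydroxy-6,7-dimethoxy-4H-chromen-4-one | COc1cc2oc(-c3cc(O)cc(O)c3OC)cc(=O)c2c(O)c1OC | target

**Step count and risks**

Total step count: 10. Longest linear sequence: 7 steps (steps 1, 2, 3, 7, 8, 9, 10; the furan branch, steps 4, 5, 6, 7, 8, 9, 10, is equally long).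

Steps most likely to fail:

1. Step 7 (bears the label). The alkyne is activated only vinylogously, so the furan may be lost to desilylation or oligomerisation before it adds. The addition may also stop at an open-chain conjugate adduct that does not close, or the regiochemistry may erode. The fallback builds ring B by the same cycloaddition on a classical acceptor and then makes ring C by known flavone chemistry. It sets out from furan 14 and acetophenone 3 and returns at 19. Furan 14 and methyl propiolate (PhMe, 60 °C), a known pairing of a 2-silyloxyfuran with an ynoate, should give methyl 3-(benzyloxy)-2-[(tert-butyldimethylsilyl)oxy]-5-hydroxybenzoate F1. Mitsunobu benzylation (BnOH, PPh3, DIAD) would give methyl 3,5-bis(benzyloxy)-2-[(tert-butyldimethylsilyl)oxy]benzoate F2. Bu4NF followed by MeI would give methyl 3,5-bis(benzyloxy)-2-methoxybenzoate F3. Claisen condensation of the dilithium dianion of 3 (LiN(SiMe3)2, THF, −78 °C → rt) with F3 would give 1-[3,5-bis(benzyloxy)-2-methoxyphenyl]-3-(6-hydroxy-2,3,4-trimethoxyphenyl)propane-1,3-dione F4. Cyclodehydration (TsOH, PhMe, 90 °C) then closes ring C to 19, and the route continues with step 10.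

2. Step 3. The pyranone and the acceptor alkyne are electrophilic, so conjugate attack of the base or of the diazophosphonate anion on the ring, or dipolar addition of the diazo reagent to the alkyne once formed, may compete with homologation. The fallback replaces the diazo route by olefination and elimination; it sets out from 7 and returns at 8. Wittig reaction of 7 with the ylide from (bromomethyl)triphenylphosphonium bromide and KOtBu (THF, −78 °C) should give 2-[(Z)-2-bromoethenyl]-5,6,7-trimethoxy-4H-chromen-4-one F5. Anti-dehydrobromination with Bu4NF in DMF at rt would then give 8.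

3. Step 10. Over-dealkylation is the main danger: once O3' and O5 carry boron, chelation can direct cleavage of the neighbouring 2'- and 6-methyl ethers, and benzyl cations that escape the scavenger can C-benzylate the electron-rich rings. The fallback separates the two deprotections and uses a reagent that acts only through the carbonyl chelate; it sets out from 19 and returns at 21. MgI2 (Et2O/PhMe, 80 °C) should cleave only the peri 5-O-methyl group and give 2-[3,5-bis(benzyloxy)-2-methoxyphenyl]-5-hydroxy-6,7-dimethoxy-4H-chromen-4-one F6. Hydrogenolysis (H2, Pd/C, EtOAc, rt) would then remove both benzyl ethers under neutral conditions to give 21.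

**Further compounds**

F1 | step 7 | methyl 3-(benzyloxy)-2-[(tert-butyldimethylsilyl)oxy]-5-hydroxybenzoate | COC(=O)c1cc(O)cc(OCc2ccccc2)c1O[Si](C)(C)C(C)(C)C
F2 | step 7 | methyl 3,5-bis(benzyloxy)-2-[(tert-butyldimethylsilyl)oxy]benzoate | COC(=O)c1cc(OCc2ccccc2)cc(OCc2ccccc2)c1O[Si](C)(C)C(C)(C)C
F3 | step 7 | methyl 3,5-bis(benzyloxy)-2-methoxybenzoate | COC(=O)c1cc(OCc2ccccc2)cc(OCc2ccccc2)c1OC
F4 | step 7 | 1-[3,5-bis(benzyloxy)-2-methoxyphenyl]-3-(6-hydroxy-2,3,4-trimethoxyphenyl)propane-1,3-dione | COc1cc(O)c(C(=O)CC(=O)c2cc(OCc3ccccc3)cc(OCc3ccccc3)c2OC)c(OC)c1OC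
F5 | step 3 | 2-[(Z)-2-bromoethenyl]-5,6,7-trimethoxy-4H-chromen-4-one | Br/C=C\c1cc(=O)c2c(OC)c(OC)c(OC)cc2o1
F6 | step 10 | 2-[3,5-bis(benzyloxy)-2-methoxyphenyl]-5-hydroxy-6,7-dimethoxy-4H-chromen-4-one | COc1cc2oc(-c3cc(OCc4ccccc4)cc(OCc4ccccc4)c3OC)cc(=O)c2c(O)c1OC
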